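**Retrosynthetic overview**
1. The 22-membered lactone (C21–O–C1) is opened to a C1–C3 β-lactone carrying a free C21–OH. The key C–O bond is made last by a strain-release ring expansion that also frees the C3–OH.
2. The open chain is cut at C7–C8 (Stille: vinylstannane β-lactone 35 + allylic chloride 27) and at C14=C15 (Julia–Kocienski: sulfone 20 + aldehyde 26).
3. C15–C30 comes from ynal 7 by δ-stannyl anti-crotylboration (C20, C21), alkyne-to-(E)-alkene reduction, acyl-Stille coupling and CBS reduction (C17). Nothing is heated above 35 °C once the (E,Z,Z)-triene exists.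
4. C8–C14 comes from a Keck allylation with a bifunctional allylstannane (C11). C1–C7 comes from an acetate aldol (C5) and a ketene–aldehyde cycloaddition (C3).
5. Ring order: the oxetan-2-one first (step 22), then the macrolactone (step 25).

Assumption: locants C1–C30 are those of the target chain (C1 lactone carbonyl, C21 lactone carbinol, C22–C30 side chain); 15, 28 and 30 are taken as catalogue compounds.

**Route**

Step 1
Reactants: 1 (2Z)-3-methylpent-2-en-4-yn-1-ol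
Product: 2 (2Z)-3-methylpent-2-en-4-ynal
Conditions: MnO2 (15 equiv), CH2Cl2, 0 °C to rt, dark; filtrate used cold
Reagents that add atoms: none
Why: Allylic alcohol oxidation with MnO2 is neutral, so the Z-enal (future C24=C25) does not isomerise.

Step 2
Reactants: 2 (2Z)-3-methylpent-2-en-4-ynal; 3 but-3-en-1-yl(triphenyl)phosphonium bromide
Product: 5 (3Z,5Z)-3-methylnona-3,5,8-trien-1-yne, via phosphorus ylide 4 (not isolated)
Conditions: 3, NaN(SiMe3)2, THF, −78 to 0 °C; then 2, −78 °C to rt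
Reagents that add atoms: none
Why: A salt-free Wittig reaction of a non-stabilised ylide gives the 26Z alkene under kinetic control.

Step 3
Reactants: 5 (3Z,5Z)-3-methylnona-3,5,8-trien-1-yne
Product: 7 (4Z,6Z)-4-methyldeca-4,6,9-trien-2-ynal, via lithium acetylide 6 (not isolated)
Conditions: n-BuLi, THF, −78 °C; DMF, −78 to 0 °C; inverse quench into aq. KH2PO4
Reagents that add atoms: N,N-dimethylformamide, CN(C)C=O
Why: Acetylide formylation with DMF and a buffered inverse quench gives the ynal (C21) without amine addition.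

Step 4
Reactants: 8 rac-but-3-yn-2-ol
Product: 9 rac-but-3-yn-2-yl methanesulfonate
Conditions: MsCl, Et3N, CH2Cl2, −78 to 0 °C
Reagents that add atoms: methanesulfonyl chloride, CS(=O)(=O)Cl
Why: Standard sulfonylation of a secondary propargylic alcohol.

Step 5
Reactants: 9 rac-but-3-yn-2-yl methanesulfonate
Product: 10 rac-tributyl(buta-1,2-dien-1-yl)stannane
Conditions: Bu3SnH, LiN(i-Pr)2, THF, 0 °C; CuBr·SMe2, −78 °C; then 9, −78 °C
Reagents that add atoms: tributyltin hydride (as tributylstannyllithium), CCCC[SnH](CCCC)CCCC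
Why: A stannylcuprate displaces the propargylic mesylate in the SN2′ sense to give the allenylstannane.

Step 6
Reactants: 7 (4Z,6Z)-4-methyldeca-4,6,9-trien-2-ynal; 10 rac-tributyl(buta-1,2-dien-1-yl)stannane
Product: 12 (1E,3R,4R,7Z,9Z)-3,7-dimethyl-1-(tributylstannyl)trideca-1,7,9,12-tetraen-5-yn-4-ol, via alpha-stannyl crotylborane 11 (not isolated)
Conditions: 10 (1.3 equiv), (lIpc)2BH [from (−)-α-pinene], toluene, −40 to −20 °C, 5 h; then 7, −78 °C; NaBO3·4H2O, THF–H2O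
Reagents that add atoms: none
Why: Enantioconvergent allene hydroboration then aldehyde crotylboration through a chair transition state (SnBu3 pseudo-equatorial, (E)-crotyl) gives the 18E vinylstannane and the anti C20-Me/C21-OH pair (20R; C21 as in the target, formally R here because alkynyl outranks C20); the borane antipode is the one predicted by the Brown model.

Step 7
Reactants: 12 (1E,3R,4R,7Z,9Z)-3,7-dimethyl-1-(tributylstannyl)trideca-1,7,9,12-tetraen-5-yn-4-ol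
Product: 13 (1E,3R,4S,5E,7Z,9Z)-3,7-dimethyl-1-(tributylstannyl)trideca-1,5,7,9,12-pentaen-4-ol
Conditions: NaAlH2(OCH2CH2OMe)2 (Red-Al), THF, 0 °C; aq. KNaC4H4O6
Reagents that add atoms: none
Why: Hydroxyl-directed trans-hydroalumination of the propargylic alcohol gives only the 22E alkene and leaves the vinylstannane and the other alkenes untouched.

Step 8
Reactants: 13 (1E,3R,4S,5E,7Z,9Z)-3,7-dimethyl-1-(tributylstannyl)trideca-1,5,7,9,12-pentaen-4-ol
Product: 14 triethylsilyl ether of 13 (21-O-TES)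
Conditions: Et3SiCl, imidazole, cat. DMAP, CH2Cl2, 0 °C to rt
Reagents that add atoms: chlorotriethylsilane, CC[Si](Cl)(CC)CC
Why: Silylation marks C21–OH with the one group that can later be removed in the presence of TBS ethers.

Step 9
Reactants: 14 triethylsilyl ether of 13; 15 3-[(1-phenyl-1H-tetrazol-5-yl)sulfanyl]propanoic acid
Product: 17 (4E,6R,7S,8E,10Z,12Z)-6,10-dimethyl-1-[(1-phenyl-1H-tetrazol-5-yl)sulfanyl]-7-[(triethylsilyl)oxy]hexadeca-4,8,10,12,15-pentaen-3-one, via acid chloride 16 (not isolated)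
Conditions: 15, (COCl)2, cat. DMF, CH2Cl2, 0 °C, evaporate; then 14, Pd2(dba)3 (2.5 mol%), P(2-furyl)3 (10 mol%), THF, 30 °C
Reagents that add atoms: none
Why: Acylative Stille coupling of a vinylstannane with an acid chloride is neutral and keeps the 18E geometry while joining C17 to C18.

Step 10
Reactants: 17 the C17 enone
Product: 18 (3S,4E,6R,7S,8E,10Z,12Z)-6,10-dimethyl-1-[(1-phenyl-1H-tetrazol-5-yl)sulfanyl]-7-[(triethylsilyl)oxy]hexadeca-4,8,10,12,15-pentaen-3-ol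
Conditions: (R)-2-methyl-CBS-oxazaborolidine (0.5 equiv), catecholborane, toluene, −78 °C
Reagents that add atoms: none
Why: CBS reduction of the enone (alkenyl as the large group) sets 17S under reagent control; catecholborane does not hydroborate the alkenes.

Step 11
Reactants: 18 the 17S allylic alcohol
Product: 19 17-O-TBS ether of 18
Conditions: TBSOTf, 2,6-lutidine, CH2Cl2, −78 °C
Reagents that add atoms: tert-butyldimethylsilyl triflate, CC(C)(C)[Si](C)(C)OS(=O)(=O)C(F)(F)F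
Why: Standard silylation; the TES ether at C21 is untouched.

Step 12
Reactants: 19 17-O-TBS sulfide
Product: 20 C15–C30 phenyltetrazolyl sulfone (17-O-TBS, 21-O-TES)
Conditions: (NH4)6Mo7O24·4H2O (20 mol%), 30% H2O2, EtOH, pH 7 buffer, 0 °C to rt
Reagents that add atoms: hydrogen peroxide, OO
Why: Molybdate-catalysed oxidation is selective for sulfur over the alkenes and silyl ethers.

Step 13
Reactants: 21 3-chloro-2-(chloromethyl)prop-1-ene
Product: 22 tributyl[2-(chloromethyl)prop-2-en-1-yl]stannane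
Conditions: Bu3SnH, LiN(i-Pr)2, THF, 0 °C; added to 21 (3 equiv), THF, −78 °C
Reagents that add atoms: tributyltin hydride (as tributylstannyllithium), CCCC[SnH](CCCC)CCCC
Why: Mono-substitution of the symmetrical bis-allylic chloride by the stannyl anion; excess 21 suppresses double substitution.

Step 14
Reactants: 22 tributyl[2-(chloromethyl)prop-2-en-1-yl]stannane; 23 methyl 4-oxobutanoate
Product: 24 methyl (4S)-6-(chloromethyl)-4-hydroxyhept-6-enoate
Conditions: (R)-BINOL (10 mol%), Ti(OiPr)4 (10 mol%), 4 Å sieves, CH2Cl2, −20 °C, 72 h; aq. NaHCO3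
Reagents that add atoms: none
Why: Keck asymmetric allylation sets 11S under catalyst control and installs C8–C10 with the exo-methylene and the allylic chloride in one step.

Step 15
Reactants: 24 methyl (4S)-6-(chloromethyl)-4-hydroxyhept-6-enoate
Product: 25 methyl (4S)-4-[(tert-butyldimethylsilyl)oxy]-6-(chloromethyl)hept-6-enoate
Conditions: TBSOTf, 2,6-lutidine, CH2Cl2, −78 °C (crude 24 used at once)
Reagents that add atoms: tert-butyldimethylsilyl triflate, CC(C)(C)[Si](C)(C)OS(=O)(=O)C(F)(F)F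
Why: Fast low-temperature silylation beats lactonisation of the γ-hydroxy ester.

Step 16
Reactants: 25 the TBS ether ester
Product: 26 (4S)-4-[(tert-butyldimethylsilyl)oxy]-6-(chloromethyl)hept-6-enal
Conditions: i-Bu2AlH (1.05 equiv), CH2Cl2, −78 °C; aq. KNaC4H4O6
Reagents that add atoms: none
Why: Partial ester reduction at −78 °C stops at the aldehyde (C14); the allylic chloride is inert.

Step 17
Reactants: 20 C15–C30 sulfone; 26 C8–C14 aldehyde
Product: 27 C8–C30 allylic chloride (11S,17S,20R,21S; 14E,18E,22E,24Z,26Z): ClCH2–C(=CH2)–CH2–CH(OTBS)–(CH2)2–CH=CH–CH2–CH(OTBS)–CH=CH–CH(Me)–CH(OTES)–CH=CH–C(Me)=CH–CH=CH–CH2–CH=CH2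
Conditions: KN(SiMe3)2 added to 20 + 26, DME, −60 °C to rt; aq. NH4Cl
Reagents that add atoms: none
Why: Julia–Kocienski olefination of a phenyltetrazolyl sulfone gives the 14E alkene; Barbier addition keeps the carbanion concentration low so the allylic chloride survives.

Step 18
Reactants: 28 (2E)-3-(tributylstannyl)prop-2-en-1-ol
Product: 29 (2E)-3-(tributylstannyl)prop-2-enal
Conditions: MnO2, CH2Cl2, rt
Reagents that add atoms: none
Why: Neutral allylic oxidation keeps the C–Sn bond and the E geometry.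

Step 19
Reactants: 29 (2E)-3-(tributylstannyl)prop-2-enal; 30 (4R)-3-acetyl-4-benzyl-1,3-thiazolidine-2-thione
Product: 32 (3S,4E)-1-[(4R)-4-benzyl-2-sulfanylidene-1,3-thiazolidin-3-yl]-3-hydroxy-5-(tributylstannyl)pent-4-en-1-one, via tin enolate 31 (not isolated)
Conditions: 30, Sn(OTf)2, N-ethylpiperidine, CH2Cl2, −50 °C; then 29, −78 °C
Reagents that add atoms: none
Why: Nagao acetate aldol through a chelated divalent-tin enolate; the auxiliary sets 5S (sense taken from the chelate model).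

Step 20
Reactants: 32 the aldol adduct
Product: 33 5-O-TBS ether of 32
Conditions: TBSOTf, 2,6-lutidine, CH2Cl2, −78 °C
Reagents that add atoms: tert-butyldimethylsilyl triflate, CC(C)(C)[Si](C)(C)OS(=O)(=O)C(F)(F)F
Why: Standard silylation; lutidine buffering protects the vinylstannane from protodestannylation.

Step 21
Reactants: 33 the silylated imide
Product: 34 (3S,4E)-3-[(tert-butyldimethylsilyl)oxy]-5-(tributylstannyl)pent-4-enal
Conditions: i-Bu2AlH, CH2Cl2, −78 °C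
Reagents that add atoms: none
Why: N-Acyl thiazolidinethiones are reduced directly to aldehydes, releasing the auxiliary.

Step 22
Reactants: 34 the C3 aldehyde
Product: 35 (4S)-4-[(2S,3E)-2-[(tert-butyldimethylsilyl)oxy]-4-(tributylstannyl)but-3-en-1-yl]oxetan-2-one
Conditions: AcCl, i-Pr2NEt, LiClO4, O-trimethylsilylquinine (10 mol%), CH2Cl2–Et2O, −78 °C
Reagents that add atoms: acetyl chloride, CC(Cl)=O
Why: Alkaloid-catalysed ketene–aldehyde [2+2] cycloaddition (Wynberg/Nelson type) builds C1–C2 and the β-lactone and sets 3S (3,5-anti) under catalyst control; the quinidine-derived pseudoenantiomer would give the 3-epimer.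

Step 23
Reactants: 27 C8–C30 allylic chloride; 35 C1–C7 β-lactone vinylstannane
Product: 36 C1–C30 β-lactone with 21-O-TES (chain of 27 joined at C8 to C7H=C6H–C5H(OTBS)–C4H2–(3S)-oxetan-2-one; 6E)
Conditions: Pd2(dba)3 (5 mol%), AsPh3 (20 mol%), NMP–THF, 35 °C
Reagents that add atoms: none
Why: Stille coupling of a vinylstannane with an allylic chloride; the 2-substituted π-allyl has equivalent termini, so one skipped diene forms and the 6E geometry is kept.

Step 24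
Reactants: 36 C1–C30 β-lactone with 21-O-TES
Product: 37 C1–C30 β-lactone with free C21–OH (5,11,17-tris-O-TBS)
Conditions: HF·pyridine, pyridine, THF, 0 °C
Reagents that add atoms: none
Why: Buffered fluoride cleaves the secondary TES ether much faster than the TBS ethers and does not open the β-lactone.

Step 25
Reactants: 37 C1–C30 β-lactone with free C21–OH
Product: 39 5,11,17-tris-O-TBS macrolactone with free C3–OH, via zinc alkoxide 38 (not isolated)
Conditions: [(BDI)ZnN(SiMe3)2] (10 mol%; BDI = HC[C(Me)N(2,6-i-Pr2C6H3)]2), toluene, 25 °C; 37 added by syringe pump over 12 h to 1 mM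
Reagents that add atoms: none
Why: Proposed new method: the divalent-zinc amide converts the only free hydroxyl (C21) into a zinc alkoxide, which inserts intramolecularly into the β-lactone by coordination–insertion with acyl–oxygen cleavage (retention at C3 and C21), driven by about 23 kcal/mol of ring strain; the resulting C3 zinc alkoxide exchanges with the C21–OH of the next substrate molecule, so the isomerisation is catalytic, needs no activating agent or C3 protection, and runs at room temperature (safe for the triene); high dilution suppresses oligomerisation; closest known reactions are zinc β-diketiminate-catalysed immortal ring-opening polymerisation of β-butyrolactone and translactonisation of hydroxy-β-lactones to γ- or δ-lactones.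

Step 26
Reactants: 39 tris-O-TBS macrolactone
Product: 40 target macrolide (3S,5S,11S,17S,20R,21S)
Conditions: HF·pyridine, pyridine, THF, 0 °C to rt
Reagents that add atoms: none
Why: Buffered global desilylation of three secondary TBS ethers; non-basic conditions avoid acyl migration and δ-lactone formation.

**Compound list**
1 | (2Z)-3-methylpent-2-en-4-yn-1-ol | OC/C=C(C)\C#C | starting material
2 | (2Z)-3-methylpent-2-en-4-ynal | O=C/C=C(C)\C#C | intermediate
3 | but-3-en-1-yl(triphenyl)phosphonium bromide | C=CCC[P+](c1ccccc1)(c1ccccc1)c1ccccc1.[Br-] | starting material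
4 | (but-3-en-1-ylidene)triphenylphosphorane | C=CCC=P(c1ccccc1)(c1ccccc1)c1ccccc1 | intermediate
5 | (3Z,5Z)-3-methylnona-3,5,8-trien-1-yne | C=CC\C=C/C=C(C)\C#C | intermediate
6 | lithium acetylide of 5 | C=CC\C=C/C=C(C)\C#C[Li] | intermediate
7 | (4Z,6Z)-4-methyldeca-4,6,9-trien-2-ynal | C=CC\C=C/C=C(C)\C#CC=O | intermediate
8 | rac-but-3-yn-2-ol | CC(O)C#C | starting material
9 | rac-but-3-yn-2-yl methanesulfonate | CC(OS(C)(=O)=O)C#C | intermediate
10 | rac-tributyl(buta-1,2-dien-1-yl)stannane | CC=C=C[Sn](CCCC)(CCCC)CCCC | intermediate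
11 | [(1R,2E)-1-(tributylstannyl)but-2-en-1-yl]bis(l-isopinocampheyl)borane | C/C=C/[C@H]([Sn](CCCC)(CCCC)CCCC)B([C@H]1C[C@H]2C[C@@H]([C@@H]1C)C2(C)C)[C@H]1C[C@H]2C[C@@H]([C@@H]1C)C2(C)C | intermediate
12 | (1E,3R,4R,7Z,9Z)-3,7-dimethyl-1-(tributylstannyl)trideca-1,7,9,12-tetraen-5-yn-4-ol | C=CC\C=C/C=C(C)\C#C[C@H](O)[C@H](C)/C=C/[Sn](CCCC)(CCCC)CCCC | intermediate
13 | (1E,3R,4S,5E,7Z,9Z)-3,7-dimethyl-1-(tributylstannyl)trideca-1,5,7,9,12-pentaen-4-ol | C=CC\C=C/C=C(C)\C=C\[C@H](O)[C@H](C)/C=C/[Sn](CCCC)(CCCC)CCCC | intermediate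
14 | triethyl{[(1E,3R,4S,5E,7Z,9Z)-3,7-dimethyl-1-(tributylstannyl)trideca-1,5,7,9,12-pentaen-4-yl]oxy}silane | C=CC\C=C/C=C(C)\C=C\[C@H](O[Si](CC)(CC)CC)[C@H](C)/C=C/[Sn](CCCC)(CCCC)CCCC | intermediate
15 | 3-[(1-phenyl-1H-tetrazol-5-yl)sulfanyl]propanoic acid | OC(=O)CCSc1nnnn1-c1ccccc1 | starting material
16 | 3-[(1-phenyl-1H-tetrazol-5-yl)sulfanyl]propanoyl chloride | ClC(=O)CCSc1nnnn1-c1ccccc1 | intermediate
17 | (4E,6R,7S,8E,10Z,12Z)-6,10-dimethyl-1-[(1-phenyl-1H-tetrazol-5-yl)sulfanyl]-7-[(triethylsilyl)oxy]hexadeca-4,8,10,12,15-pentaen-3-one | C=CC\C=C/C=C(C)\C=C\[C@H](O[Si](CC)(CC)CC)[C@H](C)/C=C/C(=O)CCSc1nnnn1-c1ccccc1 | intermediate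
18 | (3S,4E,6R,7S,8E,10Z,12Z)-6,10-dimethyl-1-[(1-phenyl-1H-tetrazol-5-yl)sulfanyl]-7-[(triethylsilyl)oxy]hexadeca-4,8,10,12,15-pentaen-3-ol | C=CC\C=C/C=C(C)\C=C\[C@H](O[Si](CC)(CC)CC)[C@H](C)/C=C/[C@@H](O)CCSc1nnnn1-c1ccccc1 | intermediate
19 | 17-O-TBS ether of 18 (C15–C30 sulfide; 17S,20R,21S) | C=CC\C=C/C=C(C)\C=C\[C@H](O[Si](CC)(CC)CC)[C@H](C)/C=C/[C@@H](O[Si](C)(C)C(C)(C)C)CCSc1nnnn1-c1ccccc1 | intermediate
20 | C15–C30 sulfone: 5-{[(3S,4E,6R,7S,8E,10Z,12Z)-3-(TBS-oxy)-6,10-dimethyl-7-(TES-oxy)hexadeca-4,8,10,12,15-pentaen-1-yl]sulfonyl}-1-phenyl-1H-tetrazole | C=CC\C=C/C=C(C)\C=C\[C@H](O[Si](CC)(CC)CC)[C@H](C)/C=C/[C@@H](O[Si](C)(C)C(C)(C)C)CCS(=O)(=O)c1nnnn1-c1ccccc1 | intermediate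
21 | 3-chloro-2-(chloromethyl)prop-1-ene | C=C(CCl)CCl | starting material
22 | tributyl[2-(chloromethyl)prop-2-en-1-yl]stannane | C=C(CCl)C[Sn](CCCC)(CCCC)CCCC | intermediate
23 | methyl 4-oxobutanoate | COC(=O)CCC=O | starting material
24 | methyl (4S)-6-(chloromethyl)-4-hydroxyhept-6-enoate | COC(=O)CC[C@H](O)CC(=C)CCl | intermediate
25 | methyl (4S)-4-[(tert-butyldimethylsilyl)oxy]-6-(chloromethyl)hept-6-enoate | COC(=O)CC[C@H](O[Si](C)(C)C(C)(C)C)CC(=C)CCl | intermediate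
26 | (4S)-4-[(tert-butyldimethylsilyl)oxy]-6-(chloromethyl)hept-6-enal | O=CCC[C@H](O[Si](C)(C)C(C)(C)C)CC(=C)CCl | intermediate
27 | C8–C30 allylic chloride (11S,17S,20R,21S; 14E,18E,22E,24Z,26Z; 11,17-bis-O-TBS, 21-O-TES) | C=CC\C=C/C=C(C)\C=C\[C@H](O[Si](CC)(CC)CC)[C@H](C)/C=C/[C@@H](O[Si](C)(C)C(C)(C)C)C/C=C/CC[C@H](O[Si](C)(C)C(C)(C)C)CC(=C)CCl | intermediate
28 | (2E)-3-(tributylstannyl)prop-2-en-1-ol | OC/C=C/[Sn](CCCC)(CCCC)CCCC | starting material
29 | (2E)-3-(tributylstannyl)prop-2-enal | O=C/C=C/[Sn](CCCC)(CCCC)CCCC | intermediate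
30 | (4R)-3-acetyl-4-benzyl-1,3-thiazolidine-2-thione | CC(=O)N1[C@H](Cc2ccccc2)CSC1=S | starting material
31 | divalent-tin enolate of 30 (triflate as second ligand) | C=C(O[Sn]OS(=O)(=O)C(F)(F)F)N1[C@H](Cc2ccccc2)CSC1=S | intermediate
32 | (3S,4E)-1-[(4R)-4-benzyl-2-sulfanylidene-1,3-thiazolidin-3-yl]-3-hydroxy-5-(tributylstannyl)pent-4-en-1-one | CCCC[Sn](CCCC)(CCCC)/C=C/[C@@H](O)CC(=O)N1[C@H](Cc2ccccc2)CSC1=S | intermediate
33 | (3S,4E)-1-[(4R)-4-benzyl-2-sulfanylidene-1,3-thiazolidin-3-yl]-3-[(tert-butyldimethylsilyl)oxy]-5-(tributylstannyl)pent-4-en-1-one | CCCC[Sn](CCCC)(CCCC)/C=C/[C@@H](O[Si](C)(C)C(C)(C)C)CC(=O)N1[C@H](Cc2ccccc2)CSC1=S | intermediate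
34 | (3S,4E)-3-[(tert-butyldimethylsilyl)oxy]-5-(tributylstannyl)pent-4-enal | CCCC[Sn](CCCC)(CCCC)/C=C/[C@@H](O[Si](C)(C)C(C)(C)C)CC=O | intermediate
35 | (4S)-4-[(2S,3E)-2-[(tert-butyldimethylsilyl)oxy]-4-(tributylstannyl)but-3-en-1-yl]oxetan-2-one | CCCC[Sn](CCCC)(CCCC)/C=C/[C@@H](O[Si](C)(C)C(C)(C)C)C[C@H]1CC(=O)O1 | intermediate
36 | C1–C30 β-lactone, 5,11,17-tris-O-TBS, 21-O-TES (3S,5S,11S,17S,20R,21S; 6E,14E,18E,22E,24Z,26Z) | C=CC\C=C/C=C(C)\C=C\[C@H](O[Si](CC)(CC)CC)[C@H](C)/C=C/[C@@H](O[Si](C)(C)C(C)(C)C)C/C=C/CC[C@H](O[Si](C)(C)C(C)(C)C)CC(=C)C/C=C/[C@@H](O[Si](C)(C)C(C)(C)C)C[C@H]1CC(=O)O1 | intermediate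
37 | C1–C30 β-lactone, 5,11,17-tris-O-TBS, free C21–OH | C=CC\C=C/C=C(C)\C=C\[C@H](O)[C@H](C)/C=C/[C@@H](O[Si](C)(C)C(C)(C)C)C/C=C/CC[C@H](O[Si](C)(C)C(C)(C)C)CC(=C)C/C=C/[C@@H](O[Si](C)(C)C(C)(C)C)C[C@H]1CC(=O)O1 | intermediate
38 | (BDI)Zn C21-alkoxide of 37 | C=CC\C=C/C=C(C)\C=C\[C@H](O[Zn]N(c1c(C(C)C)cccc1C(C)C)/C(C)=C\C(C)=N\c1c(C(C)C)cccc1C(C)C)[C@H](C)/C=C/[C@@H](O[Si](C)(C)C(C)(C)C)C/C=C/CC[C@H](O[Si](C)(C)C(C)(C)C)CC(=C)C/C=C/[C@@H](O[Si](C)(C)C(C)(C)C)C[C@H]1CC(=O)O1 | intermediate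
39 | 5,11,17-tris-O-TBS 22-membered macrolactone, free C3–OH | C=CC\C=C/C=C(C)\C=C\[C@H]1[C@H](C)/C=C/[C@@H](O[Si](C)(C)C(C)(C)C)C/C=C/CC[C@H](O[Si](C)(C)C(C)(C)C)CC(=C)C/C=C/[C@@H](O[Si](C)(C)C(C)(C)C)C[C@H](O)CC(=O)O1 | intermediate
40 | target macrolide CNP0297533.1 (3S,5S,11S,17S,20R,21S) | C=CC\C=C/C=C(C)\C=C\[C@@H]1OC(=O)C[C@@H](O)C[C@H](O)/C=C/CC(=C)C[C@@H](O)CC/C=C/C[C@H](O)/C=C/[C@H]1C | target

**Totals**
Total steps: 26. Longest linear sequence: 15 (steps 1–3, 6–12, 17, 23–26).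

**Three steps most likely to fail**

Step 25 (new ring expansion): oligomerisation or no insertion at the hindered C21 alkoxide. The fallback sets out from 36 and comes back at 40. LiOH (THF–H2O, 0 °C) opens the β-lactone at the acyl carbon to the 21-O-TES β-hydroxy acid F1. TBSOTf/2,6-lutidine, then K2CO3 in MeOH–H2O to cleave the silyl ester, gives the 3-O-TBS acid F2. HF·pyridine/pyridine removes only the TES group to give the seco-acid F3. Shiina macrolactonisation (2-methyl-6-nitrobenzoic anhydride, DMAP, CH2Cl2, 1 mM, rt) closes the ring to the tetrakis-TBS macrolactone F4, and HF·pyridine then gives 40.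

Step 23 (Stille union of two advanced fragments): slow transmetalation of the hindered stannane or loss of the β-lactone. The fallback sets out from 27 and comes back at 36. Chloride 27 is coupled instead with the small stannane 29 in excess (Pd2(dba)3, AsPh3) to give the C5 enal F5. Acetate aldol with 30 (Sn(OTf)2, N-ethylpiperidine) gives the 5S aldol adduct F6, TBSOTf gives the silyl ether F7, and i-Bu2AlH gives the C3 aldehyde F8. The ketene cycloaddition of step 22 then builds the β-lactone on the full chain to give 36.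

Step 6 (crotylboration of the sensitive ynal): incomplete allene hydroboration or erosion of anti selectivity. The fallback sets out from 7 and comes back at 12. Commercial (S)-but-3-yn-2-ol is mesylated to (S)-but-3-yn-2-yl methanesulfonate F9. Its allenylzinc (Pd(OAc)2, PPh3, Et2Zn, THF, −20 °C; Marshall propargylation, net inversion, anti-selective) adds to 7 to give the diyne alcohol F10. PdCl2(PPh3)2-catalysed hydrostannation of the terminal alkyne (Bu3SnH, THF, −20 °C) then gives 12.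

**Further compounds**
F1 | step 25 | 21-O-TES, 5,11,17-tris-O-TBS β-hydroxy acid | C=CC\C=C/C=C(C)\C=C\[C@H](O[Si](CC)(CC)CC)[C@H](C)/C=C/[C@@H](O[Si](C)(C)C(C)(C)C)C/C=C/CC[C@H](O[Si](C)(C)C(C)(C)C)CC(=C)C/C=C/[C@@H](O[Si](C)(C)C(C)(C)C)C[C@H](O)CC(=O)O
F2 | step 25 | 21-O-TES, 3,5,11,17-tetrakis-O-TBS acid | C=CC\C=C/C=C(C)\C=C\[C@H](O[Si](CC)(CC)CC)[C@H](C)/C=C/[C@@H](O[Si](C)(C)C(C)(C)C)C/C=C/CC[C@H](O[Si](C)(C)C(C)(C)C)CC(=C)C/C=C/[C@@H](O[Si](C)(C)C(C)(C)C)C[C@H](O[Si](C)(C)C(C)(C)C)CC(=O)O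
F3 | step 25 | 3,5,11,17-tetrakis-O-TBS seco-acid with free C21–OH | C=CC\C=C/C=C(C)\C=C\[C@H](O)[C@H](C)/C=C/[C@@H](O[Si](C)(C)C(C)(C)C)C/C=C/CC[C@H](O[Si](C)(C)C(C)(C)C)CC(=C)C/C=C/[C@@H](O[Si](C)(C)C(C)(C)C)C[C@H](O[Si](C)(C)C(C)(C)C)CC(=O)O
F4 | step 25 | 3,5,11,17-tetrakis-O-TBS macrolactone | C=CC\C=C/C=C(C)\C=C\[C@H]1[C@H](C)/C=C/[C@@H](O[Si](C)(C)C(C)(C)C)C/C=C/CC[C@H](O[Si](C)(C)C(C)(C)C)CC(=C)C/C=C/[C@@H](O[Si](C)(C)C(C)(C)C)C[C@H](O[Si](C)(C)C(C)(C)C)CC(=O)O1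
F5 | step 23 | C5–C30 enal (11,17-bis-O-TBS, 21-O-TES) | C=CC\C=C/C=C(C)\C=C\[C@H](O[Si](CC)(CC)CC)[C@H](C)/C=C/[C@@H](O[Si](C)(C)C(C)(C)C)C/C=C/CC[C@H](O[Si](C)(C)C(C)(C)C)CC(=C)C/C=C/C=O
F6 | step 23 | 5S aldol adduct with the thiazolidinethione auxiliary | C=CC\C=C/C=C(C)\C=C\[C@H](O[Si](CC)(CC)CC)[C@H](C)/C=C/[C@@H](O[Si](C)(C)C(C)(C)C)C/C=C/CC[C@H](O[Si](C)(C)C(C)(C)C)CC(=C)C/C=C/[C@@H](O)CC(=O)N1[C@H](Cc2ccccc2)CSC1=S
F7 | step 23 | 5-O-TBS ether of F6 | C=CC\C=C/C=C(C)\C=C\[C@H](O[Si](CC)(CC)CC)[C@H](C)/C=C/[C@@H](O[Si](C)(C)C(C)(C)C)C/C=C/CC[C@H](O[Si](C)(C)C(C)(C)C)CC(=C)C/C=C/[C@@H](O[Si](C)(C)C(C)(C)C)CC(=O)N1[C@H](Cc2ccccc2)CSC1=S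
F8 | step 23 | C3–C30 aldehyde (5,11,17-tris-O-TBS, 21-O-TES) | C=CC\C=C/C=C(C)\C=C\[C@H](O[Si](CC)(CC)CC)[C@H](C)/C=C/[C@@H](O[Si](C)(C)C(C)(C)C)C/C=C/CC[C@H](O[Si](C)(C)C(C)(C)C)CC(=C)C/C=C/[C@@H](O[Si](C)(C)C(C)(C)C)CC=O
F9 | step 6 | (S)-but-3-yn-2-yl methanesulfonate | C[C@H](OS(C)(=O)=O)C#C
F10 | step 6 | (3R,4R,7Z,9Z)-3,7-dimethyltrideca-7,9,12-trien-1,5-diyn-4-ol | C=CC\C=C/C=C(C)\C#C[C@H](O)[C@H](C)C#C
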